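## The problem

Compound 21 is a daucane ester. A cyclopentane (C1–C5) is trans-fused across C1–C5 to a cycloheptene (C5–C6–C7–C8=C9–C10–C1). C1 carries the methyl group, C4 a tertiary isopropyl carbinol, C6 the 4-hydroxybenzoate and C8 the aldehyde carbon C14. This numbering is used for every intermediate below.

Four stereocentres, three of them contiguous at the ring fusion, must be set as 1R,4R,5S,6S. The C1 methyl and H5 are trans, the C4 hydroxyl is cis to the methyl, and the C6 oxygen is cis to H5.

Closing a seven-membered ring directly onto a quaternary fusion atom is slow and gives no handle on C5, so the ring fusion is the central difficulty.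

The centres can be chained. An oxygenated C6 set first shields one face of a neighbouring ring. The configurations of two carbinols at C1 and C4 can then be translated into C1 and C5 of the bicycle. The angular methyl finally steers a nucleophile onto a C4 ketone.

The enal, the phenolic ester and the tertiary alcohol do not tolerate hydride, organometallic or strongly acidic reagents. A C4 ketone with oxygen on C6 is a β-oxy ketone, open to elimination and to epimerisation at C5. The acid step therefore has to come early, and the aryl ester and the aldehyde last.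

The enabling feature is the C1–C10 bond. C1 already holds the methyl, C2 and C5, and C10 is a plain allylic CH2. If C10 is returned from C1 to C5, C5 becomes the spiro atom of a spiro[4.5]dec-8-ene, which is a Diels–Alder ring, and C1 becomes a tertiary carbinol. The C4 oxygen next to C5 can then supply the hydrogen that ends as H5 while itself becoming the ketone that isopropyl addition needs.

## Retrosynthesis

**Aryl ester (21 ⇐ 20 ⇐ 18 + 19).** The C6–O acyl bond and the phenol silyl ether are cut first. The aryl ester would not survive the hydride and organometallic steps, so it has to be formed last. Diol 18 and the protected acid 19 are simple, and the coupling has only to distinguish a secondary from a tertiary hydroxyl.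

**C14 oxidation level and C6 silyl ether (18 ⇐ 17 ⇐ 16 ⇐ 15).** The enal is traced to the allylic alcohol 16 and the enoate 15. The ester is preferred to an aldehyde or a protected carbinol at C8 because it keeps C8=C9 electron-poor through the acid step. It asks only for a 1,2-reduction and a selective allylic oxidation.

**C4–isopropyl bond (15 ⇐ 13 + 14).** Cutting this bond removes the tertiary carbinol and one stereocentre and leaves ketone 13. The forward addition must come from the face opposite the angular methyl and must not enolise a β-silyloxy ketone, which points to an organocerium reagent.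

**C1–C10 bond, the key cut (13 ⇐ 12).** In the retro sense C10 is moved from C1 to C5 and H5 is returned to C4. Against the neighbouring cuts (C7–C8, C8=C9, C5–C6) this one turns the seven-membered ring with its quaternary fusion atom into a cyclohexene. It also turns both fusion stereocentres into consequences of two carbinol configurations. Spiro diol 12 is asked to do four things:
- ionise only at the tertiary C1;
- migrate C10, which is anti to the leaving group, and not the oxygen-bearing C6. The claim that C6 migrates poorly on electronic grounds alone is not relied on; the anti alignment is the main control;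
- take the hydride from C4 (free hydroxyl, bond held parallel to the empty orbital by the five-membered ring) and not from C6 (bulky silyl ether, non-participating);
- leave the enoate and the silyl ether untouched.

**C8–C14, C1–CH3 and C4–H bonds (12 ⇐ 11 ⇐ 9 + 10 ⇐ 8).** The ester is made from the enol triflate 11 only after the Grignard and borane steps, so neither reagent meets an ester. The methyl group comes from 10 adding to ketone 9 anti to the C6 silyloxy group, which also places the C1 hydroxyl anti to C10 as the key step requires. The two ring carbonyls of dione 8 differ only in their relation to the single stereocentre C6, so substrate control cannot be trusted to tell them apart. A Corey–Bakshi–Shibata reduction is used instead: it reads the absolute configuration, reduces C4 of the (6S)-enantiomer and sends the (6R)-enantiomer to a separable regioisomer. The price is that 8 is made as a racemate and half of it is lost here. This is accepted in preference to an enantioselective cycloaddition that has no precedent for this dienophile.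

**C6–C7 and C5–C10 bonds (8 ⇐ 7 ⇐ 5 + 6).** A Diels–Alder cut of the cyclohexene gives the doubly activated silyloxymethylidene dione 5 and the siloxydiene 6. It forms the spiro centre, places oxygen on C6 and delivers the C8–C9 enol ether regiospecifically, which no enolisation of a C8 ketone would do.

**Dienophile (5 ⇐ 4 ⇐ 1 + 2, through 3).** The C5=C6 bond comes from orthoformate condensation on cyclopentane-1,3-dione, followed by hydrolysis and O-silylation.

## Roads not taken

**Alternative 1: terpene cyclase.** The cut removes C1–C10 and C4–C5 at once. A sesquiterpene cyclase would fold (2E,6E)-farnesyl diphosphate A1 into dauca-4,8-diene A2 with the correct C1 configuration.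
- Merits: one step builds both rings and the quaternary centre. In skeleton economy nothing competes with it; the chosen plan needs eight steps to reach the same bicycle.
- Weak points: A2 has no oxygen. The target then needs a stereoselective hydration of the tetrasubstituted C4=C5 bond (OH at C4, H at C5 trans to methyl), an allylic oxidation at C6 in the presence of C3, C7 and C10, and oxidation of the C14 methyl to the aldehyde. None of these is a solved selective reaction on this diene, and the enzyme must be expressed and supplied with A1.
- Comparison: the chosen plan places every oxygen from the first steps with ordinary reagents and does not depend on late C–H oxidations.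

**Alternative 2: intramolecular Negishi coupling at C7–C8.** The cut opens the seven-membered ring between C7 and C8. Forward, zinc inserts into the primary C7–I bond of diiodide A3 and Pd(PPh3)4 (zerovalent palladium) couples the alkylzinc with the C8 alkenyl iodide to give the protected hydroazulene A4.
- Merits: the ring closure is known chemistry under mild, non-acidic conditions. All four stereocentres are in place before it, and the Z-alkenyl iodide fixes the alkene position. In predictability of the ring-forming step this road is better than the chosen one.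
- Weak points: A3 is a fully substituted cyclopentane with a quaternary carbon, a tertiary carbinol and an exocyclic carbinol, and it must be built linearly with three different protecting groups. The C7 organometallic has an alkoxy group and a hydrogen on C6, so β-elimination competes with the seven-membered reductive elimination.
- Comparison: the chosen plan offsets its riskier key step with brevity. The spiro diol is reached in seven steps, and one step then creates the ring fusion, C1, C5 and the C4 ketone.

**Alternative 3: vinylcarbenoid cyclopropanation and divinylcyclopropane Cope rearrangement.** The cut removes C7–C8 and C1–C10. Forward, methyl 2-diazobut-3-enoate A5 and the cyclopentenyl siloxydiene A6 react under Rh2(S-DOSP)4 (divalent rhodium) to give the cycloheptadiene ester A7.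
- Merits: it is convergent and a known reaction class. It delivers the C8 ester, the C8=C9 alkene and oxygen on C6 in one step. It sets C1 by asymmetric catalysis, which is better than the chosen plan's regiodivergent reduction that discards half of racemic 8.
- Weak points: A7 holds C5 and C6 as an enol ether. Unmasking gives a C6 ketone whose C5 is flanked by two carbonyl-level carbons and equilibrates freely. Reduction at C6 would have to come from the face of the angular methyl. The Cope step must also form a quaternary centre from a tetrasubstituted alkene.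
- Comparison: the chosen plan fixes C6 before the ring expansion and sets C5 by a stereospecific suprafacial shift, so neither centre is left to equilibration.

Key step: step 8

**Remarks before the steps.**
- Assumption: the O-silyl derivative 5 reacts as the exocyclic silyloxymethylidene tautomer drawn. The ring silyl enol ether isomer is expected to interconvert with it by O-to-O silyl shift, and only the exocyclic form is a doubly activated dienophile.
- Compounds 7 and 8 are racemates. Absolute configuration enters in step 5.
- Names of spiro and bicyclic compounds use the route numbering defined above.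

## Route

Step 1
Reactants: 1 cyclopentane-1,3-dione; 2 triethyl orthoformate
Product: 4 2-(hydroxymethylidene)cyclopentane-1,3-dione, via 2-(ethoxymethylidene)cyclopentane-1,3-dione 3 (not isolated)
Conditions: HC(OEt)3, Ac2O, 110 °C; then H2O, THF, rt
Reagents that add atoms: water, O
Why: Orthoformate condensation at the doubly activated C2 of a 1,3-dione gives the ethoxymethylidene compound, a vinylogous ester that water should hydrolyse readily to the formyl enol.

Step 2
Reactants: 4 2-(hydroxymethylidene)cyclopentane-1,3-dione
Product: 5 2-{[tri(propan-2-yl)silyl]oxymethylidene}cyclopentane-1,3-dione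
Conditions: TIPSCl, Et3N, CH2Cl2, 0 °C; used without chromatography
Reagents that add atoms: chlorotri(propan-2-yl)silane, CC(C)[Si](Cl)(C(C)C)C(C)C
Why: O-silylation of a strongly acidic enol with a silyl chloride and amine base. The bulky silyl group slows hydrolysis and later serves as the C6 protecting group, and a silyloxy group donates less into the alkene than an alkoxy group, which keeps 5 a competent dienophile.

Step 3
Reactants: 5 2-{[tri(propan-2-yl)silyl]oxymethylidene}cyclopentane-1,3-dione; 6 2-(trimethylsilyloxy)buta-1,3-diene
Product: 7 racemic 6-[tri(propan-2-yl)silyl]oxy-8-(trimethylsilyloxy)spiro[4.5]dec-8-ene-1,4-dione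
Conditions: toluene, 90 °C, sealed tube; used crude
Reagents that add atoms: none
Why: Normal-demand Diels–Alder reaction of a 2-alkylidene-1,3-dione with a 2-siloxydiene. The nucleophilic CH2 terminus of the diene bonds to C6 and the other terminus to C5, so the enol ether is formed at C8=C9 and C6 as a racemate. A hetero-Diels–Alder adduct through a ring carbonyl would be an allyl vinyl ether that should converge on 7 by Claisen rearrangement at this temperature.

Step 4
Reactants: 7 racemic 6-[tri(propan-2-yl)silyl]oxy-8-(trimethylsilyloxy)spiro[4.5]dec-8-ene-1,4-dione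
Product: 8 racemic 1,4-dioxo-6-[tri(propan-2-yl)silyl]oxyspiro[4.5]dec-8-en-8-yl trifluoromethanesulfonate
Conditions: PhNTf2, CsF, DME, rt
Reagents that add atoms: N-phenylbis(trifluoromethanesulfonimide), FC(F)(F)S(=O)(=O)N(c1ccccc1)S(=O)(=O)C(F)(F)F
Why: Fluoride cleaves the trimethylsilyl enol ether and the regiodefined enolate is trapped at once as the enol triflate. The triflimide is present from the start so that the enolate has no lifetime for proton transfer or retro-Michael opening, and the secondary TIPS ether should not be touched by CsF.

Step 5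
Reactants: 8 racemic 1,4-dioxo-6-[tri(propan-2-yl)silyl]oxyspiro[4.5]dec-8-en-8-yl trifluoromethanesulfonate
Product: 9 (4S,5R,6S)-4-hydroxy-1-oxo-6-[tri(propan-2-yl)silyl]oxyspiro[4.5]dec-8-en-8-yl trifluoromethanesulfonate
Conditions: (R)-2-methyl-CBS-oxazaborolidine (0.3 equiv), catecholborane, toluene, −78 °C; chromatography
Reagents that add atoms: none
Why: Corey–Bakshi–Shibata reduction of a 2,2-disubstituted cyclopentane-1,3-dione. Hydride comes from the C10 face, anti to the silyloxy-bearing C6, and the (R)-catalyst (quaternary C5 as the large group) forms the (S)-carbinol, which for the (6S)-enantiomer means reduction at C4 and sets C4 and C5. The (6R)-enantiomer is matched only at its other carbonyl and is removed at this point by chromatography.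

Step 6
Reactants: 9 (4S,5R,6S)-4-hydroxy-1-oxo-6-[tri(propan-2-yl)silyl]oxyspiro[4.5]dec-8-en-8-yl trifluoromethanesulfonate; 10 methylmagnesium bromide
Product: 11 (1R,4S,5R,6S)-1,4-dihydroxy-1-methyl-6-[tri(propan-2-yl)silyl]oxyspiro[4.5]dec-8-en-8-yl trifluoromethanesulfonate
Conditions: MeMgBr (3 equiv), THF, −78 to −40 °C
Reagents that add atoms: none
Why: Grignard 1,2-addition to the remaining cyclopentanone from the C10 face, anti to the C6 silyloxy group and the C4 alkoxide. The new hydroxyl therefore ends cis to C6 and anti to C10, and the enol triflate should be inert at this temperature.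

Step 7
Reactants: 11 (1R,4S,5R,6S)-1,4-dihydroxy-1-methyl-6-[tri(propan-2-yl)silyl]oxyspiro[4.5]dec-8-en-8-yl trifluoromethanesulfonate
Product: 12 methyl (1R,4S,5R,6S)-1,4-dihydroxy-1-methyl-6-[tri(propan-2-yl)silyl]oxyspiro[4.5]dec-8-ene-8-carboxylate
Conditions: Pd(OAc)2 (5 mol%), PPh3, CO (1 atm), MeOH, Et3N, DMF, rt
Reagents that add atoms: carbon monoxide, [C-]#[O+]; methanol, CO
Why: Palladium-catalysed methoxycarbonylation of an enol triflate (oxidative addition, CO insertion, methanolysis), which runs at room temperature and tolerates free hydroxyls.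

Step 8
Reactants: 12 methyl (1R,4S,5R,6S)-1,4-dihydroxy-1-methyl-6-[tri(propan-2-yl)silyl]oxyspiro[4.5]dec-8-ene-8-carboxylate
Product: 13 methyl (1R,5S,6S)-1-methyl-4-oxo-6-[tri(propan-2-yl)silyl]oxybicyclo[5.3.0]dec-8-ene-8-carboxylate (trans ring fusion)
Conditions: TfOH (10 mol%), CH2Cl2/(CF3)2CHOH 4:1, −40 to 0 °C; Et3N quench
Reagents that add atoms: none
Why: Proposed new method: protonation and loss of water at the tertiary C1 carbinol should be assisted by the C5–C10 bond, which stands anti to the leaving group, so that C10 shifts from C5 to C1 with inversion at C1 (Wagner–Meerwein 1,2-alkyl shift); the tertiary C5 cation is then quenched by a suprafacial 1,2-hydride shift from the neighbouring C4 carbinol, whose protonated carbonyl loses a proton (semipinacol termination). The closest known reaction types are the acid-induced Wagner–Meerwein ring expansion of spirocyclic tertiary carbinols and the pinacol-type 1,2-hydride shift of a β-hydroxy carbocation; their coupling on a spiro[4.5]decene-1,4-diol has not been shown. The seven-membered ring is closed by ring expansion of the cyclohexene through a three-centre 1,2-shift transition state that inserts C1 into the C5–C10 bond, not by an end-to-end cyclisation. C1 is controlled by the anti migration of C10, which leaves the methyl cis to C6; C5 is controlled by the C4 hydrogen, which lies on the face that C10 has left and can be delivered only to that face, so H5 ends trans to the methyl; C6 is not touched. The step needs C10 to migrate and not C6, and the hydride to come from C4 and not from C6. The first is secured by the anti-periplanar alignment of C10 (C6 is syn to the leaving group) and by the inductive effect of the C6 oxygen; the second by the C4–H bond being held parallel to the empty orbital by the five-membered ring and by a free hydroxyl being a better donor than a bulky, non-participating silyl ether. Fragmentation of the 1,3-diol is disfavoured because the C4–C5 bond lies in the nodal plane of the C1 cation, and the electron-poor enoate should neither be protonated nor intercept the cations. Catalytic acid in a weakly nucleophilic fluoroalcohol medium at low temperature is chosen to limit elimination, loss of the silyl group and epimerisation of the β-silyloxy ketone.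

Step 9
Reactants: 13 methyl (1R,5S,6S)-1-methyl-4-oxo-6-[tri(propan-2-yl)silyl]oxybicyclo[5.3.0]dec-8-ene-8-carboxylate; 14 isopropylmagnesium chloride
Product: 15 methyl (1R,4R,5S,6S)-4-hydroxy-1-methyl-4-(propan-2-yl)-6-[tri(propan-2-yl)silyl]oxybicyclo[5.3.0]dec-8-ene-8-carboxylate
Conditions: iPrMgCl, CeCl3, THF, −78 °C
Reagents that add atoms: none
Why: Organocerium 1,2-addition to a hindered, enolisable ketone, chosen to suppress enolisation, β-hydride reduction and β-elimination of the silyloxy group. Attack anti to the angular C1 methyl puts the isopropyl group cis to H5 and the hydroxyl cis to the methyl (4R), and the conjugated ester should be much slower than the ketone at −78 °C.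

Step 10
Reactants: 15 methyl (1R,4R,5S,6S)-4-hydroxy-1-methyl-4-(propan-2-yl)-6-[tri(propan-2-yl)silyl]oxybicyclo[5.3.0]dec-8-ene-8-carboxylate
Product: 16 (1R,4R,5S,6S)-8-(hydroxymethyl)-1-methyl-4-(propan-2-yl)-6-[tri(propan-2-yl)silyl]oxybicyclo[5.3.0]dec-8-en-4-ol
Conditions: i-Bu2AlH (4 equiv), CH2Cl2, −78 °C; Rochelle salt work-up
Reagents that add atoms: none
Why: 1,2-Reduction of an α,β-unsaturated ester to the allylic alcohol by an aluminium hydride; the tertiary alkoxide and the silyl ether are inert.

Step 11
Reactants: 16 (1R,4R,5S,6S)-8-(hydroxymethyl)-1-methyl-4-(propan-2-yl)-6-[tri(propan-2-yl)silyl]oxybicyclo[5.3.0]dec-8-en-4-ol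
Product: 17 (1R,4R,5S,6S)-4-hydroxy-1-methyl-4-(propan-2-yl)-6-[tri(propan-2-yl)silyl]oxybicyclo[5.3.0]dec-8-ene-8-carbaldehyde
Conditions: MnO2, CH2Cl2, rt
Reagents that add atoms: none
Why: Chemoselective oxidation of a primary allylic alcohol to the enal; the tertiary alcohol cannot be oxidised.

Step 12
Reactants: 17 (1R,4R,5S,6S)-4-hydroxy-1-methyl-4-(propan-2-yl)-6-[tri(propan-2-yl)silyl]oxybicyclo[5.3.0]dec-8-ene-8-carbaldehyde
Product: 18 (1R,4R,5S,6S)-4,6-dihydroxy-1-methyl-4-(propan-2-yl)bicyclo[5.3.0]dec-8-ene-8-carbaldehyde
Conditions: Bu4NF, AcOH, THF, rt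
Reagents that add atoms: none
Why: Fluoride cleavage of the secondary silyl ether, buffered with acetic acid to protect the enal from base. No carbonyl is β to either hydroxyl at this stage, so retro-aldol and elimination pathways are absent.

Step 13
Reactants: 18 (1R,4R,5S,6S)-4,6-dihydroxy-1-methyl-4-(propan-2-yl)bicyclo[5.3.0]dec-8-ene-8-carbaldehyde; 19 4-[tert-butyl(dimethyl)silyl]oxybenzoic acid
Product: 20 (1R,4R,5S,6S)-8-formyl-4-hydroxy-1-methyl-4-(propan-2-yl)bicyclo[5.3.0]dec-8-en-6-yl 4-[tert-butyl(dimethyl)silyl]oxybenzoate
Conditions: DCC, DMAP, CH2Cl2, rt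
Reagents that add atoms: none
Why: Steglich esterification. The secondary C6 hydroxyl is acylated and the tertiary C4 hydroxyl is not; the configuration at C6 is retained because the C–O bond is not broken.

Step 14
Reactants: 20 (1R,4R,5S,6S)-8-formyl-4-hydroxy-1-methyl-4-(propan-2-yl)bicyclo[5.3.0]dec-8-en-6-yl 4-[tert-butyl(dimethyl)silyl]oxybenzoate
Product: 21 (1R,4R,5S,6S)-8-formyl-4-hydroxy-1-methyl-4-(propan-2-yl)bicyclo[5.3.0]dec-8-en-6-yl 4-hydroxybenzoate (CNP0267880.1)
Conditions: Bu4NF, AcOH, THF, 0 °C
Reagents that add atoms: none
Why: Aryl silyl ethers are cleaved by buffered fluoride within minutes under conditions that should leave the benzoate ester, the enal and the tertiary alcohol untouched.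

## Compound list

1 | cyclopentane-1,3-dione | O=C1CCC(=O)C1 | starting material
2 | triethyl orthoformate | CCOC(OCC)OCC | starting material
3 | 2-(ethoxymethylidene)cyclopentane-1,3-dione | CCOC=C1C(=O)CCC1=O | intermediate (not isolated)
4 | 2-(hydroxymethylidene)cyclopentane-1,3-dione | OC=C1C(=O)CCC1=O | intermediate
5 | 2-{[tri(propan-2-yl)silyl]oxymethylidene}cyclopentane-1,3-dione | CC(C)[Si](OC=C1C(=O)CCC1=O)(C(C)C)C(C)C | intermediate
6 | 2-(trimethylsilyloxy)buta-1,3-diene | C=CC(=C)O[Si](C)(C)C | starting material
7 | racemic 6-[tri(propan-2-yl)silyl]oxy-8-(trimethylsilyloxy)spiro[4.5]dec-8-ene-1,4-dione | O=C1CCC(=O)C12CC=C(O[Si](C)(C)C)CC2O[Si](C(C)C)(C(C)C)C(C)C | intermediate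
8 | racemic 1,4-dioxo-6-[tri(propan-2-yl)silyl]oxyspiro[4.5]dec-8-en-8-yl trifluoromethanesulfonate | O=C1CCC(=O)C12CC=C(OS(=O)(=O)C(F)(F)F)CC2O[Si](C(C)C)(C(C)C)C(C)C | intermediate
9 | (4S,5R,6S)-4-hydroxy-1-oxo-6-[tri(propan-2-yl)silyl]oxyspiro[4.5]dec-8-en-8-yl trifluoromethanesulfonate | O=C1CC[C@H](O)[C@@]12CC=C(OS(=O)(=O)C(F)(F)F)C[C@@H]2O[Si](C(C)C)(C(C)C)C(C)C | intermediate
10 | methylmagnesium bromide | C[Mg]Br | starting material
11 | (1R,4S,5R,6S)-1,4-dihydroxy-1-methyl-6-[tri(propan-2-yl)silyl]oxyspiro[4.5]dec-8-en-8-yl trifluoromethanesulfonate | C[C@@]1(O)CC[C@H](O)[C@@]12CC=C(OS(=O)(=O)C(F)(F)F)C[C@@H]2O[Si](C(C)C)(C(C)C)C(C)C | intermediate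
12 | methyl (1R,4S,5R,6S)-1,4-dihydroxy-1-methyl-6-[tri(propan-2-yl)silyl]oxyspiro[4.5]dec-8-ene-8-carboxylate | C[C@@]1(O)CC[C@H](O)[C@@]12CC=C(C(=O)OC)C[C@@H]2O[Si](C(C)C)(C(C)C)C(C)C | intermediate
13 | methyl (1R,5S,6S)-1-methyl-4-oxo-6-[tri(propan-2-yl)silyl]oxybicyclo[5.3.0]dec-8-ene-8-carboxylate, trans-fused | O=C1CC[C@]2(C)CC=C(C(=O)OC)C[C@H](O[Si](C(C)C)(C(C)C)C(C)C)[C@H]21 | intermediate
14 | isopropylmagnesium chloride | CC(C)[Mg]Cl | starting material
15 | methyl (1R,4R,5S,6S)-4-hydroxy-1-methyl-4-(propan-2-yl)-6-[tri(propan-2-yl)silyl]oxybicyclo[5.3.0]dec-8-ene-8-carboxylate | CC(C)[C@]1(O)CC[C@]2(C)CC=C(C(=O)OC)C[C@H](O[Si](C(C)C)(C(C)C)C(C)C)[C@H]21 | intermediate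
16 | (1R,4R,5S,6S)-8-(hydroxymethyl)-1-methyl-4-(propan-2-yl)-6-[tri(propan-2-yl)silyl]oxybicyclo[5.3.0]dec-8-en-4-ol | CC(C)[C@]1(O)CC[C@]2(C)CC=C(CO)C[C@H](O[Si](C(C)C)(C(C)C)C(C)C)[C@H]21 | intermediate
17 | (1R,4R,5S,6S)-4-hydroxy-1-methyl-4-(propan-2-yl)-6-[tri(propan-2-yl)silyl]oxybicyclo[5.3.0]dec-8-ene-8-carbaldehyde | CC(C)[C@]1(O)CC[C@]2(C)CC=C(C=O)C[C@H](O[Si](C(C)C)(C(C)C)C(C)C)[C@H]21 | intermediate
18 | (1R,4R,5S,6S)-4,6-dihydroxy-1-methyl-4-(propan-2-yl)bicyclo[5.3.0]dec-8-ene-8-carbaldehyde | CC(C)[C@]1(O)CC[C@]2(C)CC=C(C=O)C[C@H](O)[C@H]21 | intermediate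
19 | 4-[tert-butyl(dimethyl)silyl]oxybenzoic acid | CC(C)(C)[Si](C)(C)Oc1ccc(cc1)C(O)=O | starting material
20 | (1R,4R,5S,6S)-8-formyl-4-hydroxy-1-methyl-4-(propan-2-yl)bicyclo[5.3.0]dec-8-en-6-yl 4-[tert-butyl(dimethyl)silyl]oxybenzoate | CC(C)[C@]1(O)CC[C@]2(C)CC=C(C=O)C[C@H](OC(=O)c3ccc(O[Si](C)(C)C(C)(C)C)cc3)[C@H]21 | intermediate
21 | (1R,4R,5S,6S)-8-formyl-4-hydroxy-1-methyl-4-(propan-2-yl)bicyclo[5.3.0]dec-8-en-6-yl 4-hydroxybenzoate | CC(C)[C@]1(O)CC[C@]2(C)CC=C(C=O)C[C@H](OC(=O)c3ccc(O)cc3)[C@H]21 | target

## Step count and least certain steps

Total: 14 steps, all in one line. Longest linear sequence: 14 steps from 1.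

**Step 8 (key step).** The cation chemistry may leave the intended channel in several ways: migration of the oxygen-bearing C6 in place of C10 if ionisation is not assisted, hydride delivery from C6 in place of C4, plain dehydration without rearrangement, acid loss of the silyl group, or epimerisation at C5 and β-elimination in the product.

Fallback (known chemistry, different approach; leaves the route at 1 and returns at 13). The C1–C10 bond is not made by migration; the quaternary centre is set by conjugate addition and the seven-membered ring is closed at C8=C9 by ring-closing metathesis.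
- 1 is etherified with 2-methylpropan-1-ol (TsOH, toluene, reflux) to the vinylogous ester 3-(2-methylpropoxy)cyclopent-2-en-1-one F1.
- Addition of prop-2-enylmagnesium bromide and aqueous acid (Stork–Danheiser sequence) gives 3-(prop-2-enyl)cyclopent-2-en-1-one F2.
- Copper-catalysed enantioselective conjugate addition of 10 (Cu(OTf)2 with a chiral N-heterocyclic carbene ligand) creates C1. The magnesium enolate is trapped by aldol addition to methyl 2-methylidene-4-oxobutanoate, anti to the allyl group and through a closed chair transition state, to give methyl (4S)-4-hydroxy-2-methylidene-4-[(1S,2R)-2-methyl-5-oxo-2-(prop-2-enyl)cyclopentyl]butanoate F3.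
- Silylation (TIPSOTf, 2,6-lutidine) gives methyl (4S)-2-methylidene-4-[(1S,2R)-2-methyl-5-oxo-2-(prop-2-enyl)cyclopentyl]-4-[tri(propan-2-yl)silyl]oxybutanoate F4.
- Ring-closing metathesis of the allyl group with the acrylate unit (second-generation Hoveyda–Grubbs catalyst, toluene, 80 °C) gives 13.

**Step 3.** The push-pull dienophile may react too slowly, react through its oxa-diene face without the subsequent Claisen rearrangement, or lose its silyl group by transfer before cycloaddition.

Fallback (leaves at 1, returns at 12). The cyclohexene is built by aldol addition and metathesis.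
- C-allylation of 1 (prop-2-enyl bromide, aqueous KOH) gives 2-(prop-2-enyl)cyclopentane-1,3-dione F5.
- TIPSOTf and Et3N give 2-(prop-2-enyl)-3-[tri(propan-2-yl)silyl]oxycyclopent-2-en-1-one F6.
- TIPSOTf-catalysed Mukaiyama aldol addition to methyl 2-methylidene-4-oxobutanoate with silyl transfer gives racemic methyl 4-[2,5-dioxo-1-(prop-2-enyl)cyclopentyl]-2-methylidene-4-[tri(propan-2-yl)silyl]oxybutanoate F7.
- Ring-closing metathesis (second-generation Grubbs catalyst) gives racemic methyl 1,4-dioxo-6-[tri(propan-2-yl)silyl]oxyspiro[4.5]dec-8-ene-8-carboxylate F8.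
- The reduction of step 5 applied to F8 gives methyl (4S,5R,6S)-4-hydroxy-1-oxo-6-[tri(propan-2-yl)silyl]oxyspiro[4.5]dec-8-ene-8-carboxylate F9.
- Addition of 10 with CeCl3 at −78 °C gives 12.

**Step 5.** Catalyst control may not fully override the steric preference for the carbonyl remote from the silyloxy group. The wanted enantiomer is then partly reduced at the wrong carbonyl and the return of 9 falls; over-reduction to diols is a second drain.

Fallback (leaves at 8, returns at 11). The order is reversed so that the substrate chooses the carbonyl and the catalyst only sorts enantiomers.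
- 10 is added first to racemic 8. The carbonyl remote from the silyloxy group should react from the C10 face, giving racemic (1R*,5R*,6S*)-1-hydroxy-1-methyl-4-oxo-6-[tri(propan-2-yl)silyl]oxyspiro[4.5]dec-8-en-8-yl trifluoromethanesulfonate F10.
- Reduction of F10 with the (R)-oxazaborolidine and catecholborane is then a kinetic resolution. Only the (6S)-enantiomer presents its remaining ketone with catalyst and substrate preferences aligned, and it gives 11. The unreacted enantiomer is separated.

**Step 9.** The secondary Grignard reagent may enolise or reduce the hindered ketone, trigger β-elimination of the silyloxy group through the enolate, or attack the ester.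

Fallback (leaves at 13, returns at 15). An sp2 nucleophile without β-hydrogens for hydride transfer is used.
- Prop-1-en-2-ylmagnesium bromide with CeCl3 at −78 °C adds anti to the angular methyl to give methyl (1R,4S,5S,6S)-4-hydroxy-1-methyl-4-(prop-1-en-2-yl)-6-[tri(propan-2-yl)silyl]oxybicyclo[5.3.0]dec-8-ene-8-carboxylate F11.
- Hydrogenation of the 1,1-disubstituted alkene with RhCl(PPh3)3 and H2, which should spare the trisubstituted conjugated alkene, gives 15.

## Further compounds

F1 | step 8 | 3-(2-methylpropoxy)cyclopent-2-en-1-one | CC(C)COC1=CC(=O)CC1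
F2 | step 8 | 3-(prop-2-enyl)cyclopent-2-en-1-one | C=CCC1=CC(=O)CC1
F3 | step 8 | methyl (4S)-4-hydroxy-2-methylidene-4-[(1S,2R)-2-methyl-5-oxo-2-(prop-2-enyl)cyclopentyl]butanoate | O=C1CC[C@](C)(CC=C)[C@H]1[C@@H](O)CC(=C)C(=O)OC
F4 | step 8 | methyl (4S)-2-methylidene-4-[(1S,2R)-2-methyl-5-oxo-2-(prop-2-enyl)cyclopentyl]-4-[tri(propan-2-yl)silyl]oxybutanoate | O=C1CC[C@](C)(CC=C)[C@H]1[C@H](CC(=C)C(=O)OC)O[Si](C(C)C)(C(C)C)C(C)C
F5 | step 3 | 2-(prop-2-enyl)cyclopentane-1,3-dione | C=CCC1C(=O)CCC1=O
F6 | step 3 | 2-(prop-2-enyl)-3-[tri(propan-2-yl)silyl]oxycyclopent-2-en-1-one | C=CCC1=C(O[Si](C(C)C)(C(C)C)C(C)C)CCC1=O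
F7 | step 3 | racemic methyl 4-[2,5-dioxo-1-(prop-2-enyl)cyclopentyl]-2-methylidene-4-[tri(propan-2-yl)silyl]oxybutanoate | C=CCC1(C(=O)CCC1=O)C(CC(=C)C(=O)OC)O[Si](C(C)C)(C(C)C)C(C)C
F8 | step 3 | racemic methyl 1,4-dioxo-6-[tri(propan-2-yl)silyl]oxyspiro[4.5]dec-8-ene-8-carboxylate | O=C1CCC(=O)C12CC=C(C(=O)OC)CC2O[Si](C(C)C)(C(C)C)C(C)C
F9 | step 3 | methyl (4S,5R,6S)-4-hydroxy-1-oxo-6-[tri(propan-2-yl)silyl]oxyspiro[4.5]dec-8-ene-8-carboxylate | O=C1CC[C@H](O)[C@@]12CC=C(C(=O)OC)C[C@@H]2O[Si](C(C)C)(C(C)C)C(C)C
F10 | step 5 | racemic (1R*,5R*,6S*)-1-hydroxy-1-methyl-4-oxo-6-[tri(propan-2-yl)silyl]oxyspiro[4.5]dec-8-en-8-yl trifluoromethanesulfonate (one enantiomer drawn) | C[C@@]1(O)CCC(=O)[C@@]12CC=C(OS(=O)(=O)C(F)(F)F)C[C@@H]2O[Si](C(C)C)(C(C)C)C(C)C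
F11 | step 9 | methyl (1R,4S,5S,6S)-4-hydroxy-1-methyl-4-(prop-1-en-2-yl)-6-[tri(propan-2-yl)silyl]oxybicyclo[5.3.0]dec-8-ene-8-carboxylate | CC(=C)[C@]1(O)CC[C@]2(C)CC=C(C(=O)OC)C[C@H](O[Si](C(C)C)(C(C)C)C(C)C)[C@H]21
A1 | alternative 1 | (2E,6E)-farnesyl diphosphate | CC(C)=CCC/C(C)=C/CC/C(C)=C/COP(O)(=O)OP(O)(O)=O
A2 | alternative 1 | dauca-4,8-diene | CC(C)C1=C2CCC(C)=CC[C@@]2(C)CC1
A3 | alternative 2 | diiodide with the primary C7 iodide and the (Z)-C8 alkenyl iodide | CC(C)[C@]1(O[Si](CC)(CC)CC)CC[C@](C)(C/C=C(\I)CO[Si](C)(C)C(C)(C)C)[C@H]1[C@H](CI)OCc1ccc(OC)cc1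
A4 | alternative 2 | protected hydroazulene (C4 triethylsilyl ether, C6 4-methoxybenzyl ether, C14 tert-butyldimethylsilyl ether) | CC(C)[C@]1(O[Si](CC)(CC)CC)CC[C@]2(C)CC=C(CO[Si](C)(C)C(C)(C)C)C[C@H](OCc3ccc(OC)cc3)[C@H]21
A5 | alternative 3 | methyl 2-diazobut-3-enoate | COC(=O)C(=[N+]=[N-])C=C
A6 | alternative 3 | 6-{1-[tert-butyl(dimethyl)silyl]oxyethenyl}-7-methyl-1,4-dioxaspiro[4.4]non-6-ene | C=C(O[Si](C)(C)C(C)(C)C)C1=C(C)CCC12OCCO2
A7 | alternative 3 | bicyclic cycloheptadiene ester (C4 ketal, C6 silyl enol ether) | C1COC2(O1)CC[C@]3(C)CC=C(C(=O)OC)CC(O[Si](C)(C)C(C)(C)C)=C23
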